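**Remarks on the chemistry (assumptions and corrections)**

- Atom labels: ring carbons C1–C10; C1' is the CH2OAc carbon on C1; C11 is the exocyclic oxirane carbon on C8, bearing CH3 and C12H2OAc.
- The C6 hydroxyl is carried as its tert-butyldiphenylsilyl ether rather than the tert-butyldimethylsilyl ether. This changes the protecting group only, and it lets the two allylic hydroxyls be freed by mild acid while C6 stays masked.
- The C12 oxygen is carried as an acetal, not a silyl ether, through the alkenyllithium step: a silyloxymethyl group cis to C8–Li would invite a 1,4 O→C silyl shift.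
- C8 has the descriptor R in the acyclic compounds 22–24 and S in 27, although its geometry never changes. The CIP ranking of its C7 and C9 arms inverts once C6 carries more oxygen.
- The tartrate assignment was checked by descriptor analogy and stands: L-(+)-tartrate gives the 2S series with geraniol-type alcohols, so D-(−)-diethyl tartrate should give R at C1 and at C11.
- In alternative 3 the name of the dienone needs correcting; see there.

## Structural features

Compound 27 is a germacrane-type ten-membered carbocycle (ring A, C1–C10) with an E trisubstituted enone, C4=C5(CH3)–C6=O. Oxirane B is fused across C1–C10 (C1 quaternary with C1'H2OAc, C10–H, the ring bonds to C2 and C9 cis on the oxirane). Oxirane C is spiro at C8, with the exocyclic carbon C11 carrying CH3 and C12H2OAc. The stereocentres come in two adjacent pairs, C1/C10 and C8/C11, separated only by the C9 methylene, and three of the four are fully substituted. The fragile elements are the β,γ-epoxy ketone (enolisation towards C7 opens oxirane C), the acid-sensitive tetrasubstituted oxirane, two primary acetates and the strained E-cycloalkene. The real difficulty is to set absolute and relative configuration at four oxygenated centres of a mobile medium ring and then close that ring without losing them. The key step exploits that C1'–C1–C10 (oxirane B) and C12–C11–C8 (oxirane C) are both acetylated 2,3-epoxy primary alcohols with R carbinol-bearing carbons (C1, C11). Their distal carbons (C10, C8) follow from alkene geometry, so one tartrate enantiomer can build both oxiranes on an acyclic dienediol.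

## Logic of the disconnections

**27 ⇒ 26.** No skeletal bond is cut; the C6 carbonyl is traced back to a carbinol. The enone is β,γ to oxirane C and is best made last. The gain is that ring closure may deliver an alcohol of either configuration. The demand is a neutral, non-enolising oxidant.

**26 ⇒ 25.** The C5–C6 ring bond is cut. It joins an sp2 carbon to an oxygenated carbon and lies remote from all four stereocentres. The gain is an open chain that already holds every stereocentre and ends in an E iodoalkene and an aldehyde. The demand is a chemoselective alkenyl–aldehyde coupling that keeps the E geometry, tolerates oxiranes and acetates, and works at high dilution.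

**25 ⇒ 24 ⇒ 23 ⇒ 22.** Only functional groups change: the C6 aldehyde goes back to the silyl ether and the two acetates to free hydroxyls. The aldehyde is β,γ to oxirane C and must exist only just before closure. Acetylation directly after epoxidation caps the epoxy alcohols. The demand is a C6 silyl group that comes off under buffered fluoride.

**22 ⇒ 20.** The four C–O bonds C1–O, C10–O, C8–O and C11–O are cut. All four stereocentres belong to two 2,3-epoxy alcohol units, so removing both oxygens leaves an achiral dienediol. The gain is two rings and four stereocentres in one step. The demand is E geometry at C10=C1, Z geometry at C8=C11, free C1' and C12 hydroxyls, a masked C6 oxygen, and one tartrate enantiomer acting on both alkenes.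

**20 ⇒ 19 ⇒ 17.** The C5–I and C4–H bonds are cut back to the C4≡C5 alkyne, and the C1' and C12 hydroxyls are re-protected. An iodoalkene cannot pass through the organolithium and Grignard steps, so it is made late from a robust alkyne. The demand is syn hydrometalation with the metal on C5, and acid-labile groups at C1' and C12 that leave in the presence of the C6 silyl ether.

**17 ⇒ 13 + 14.** The C7–C8 bond (and the O–Si bond) is cut. The two-carbon oxygenated arm is an epoxide-opening product of a C8 alkenyl nucleophile. The gain is a return to an alkenyl iodide. The demand is retention of geometry in the iodine–lithium exchange and a non-migrating protecting group on the cis C12 oxygen.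

**13 ⇒ 12 ⇒ 10.** The C11–CH3 and C8–I bonds are cut. Anti addition of methyl and metal across a propargylic alcohol sets the tetrasubstituted geometry in one operation, using the C12 hydroxyl as anchor. The gain is an alkyne. The demand is methyl to C11, metal to C8, and no reaction at the C4≡C5 alkyne.

**10 ⇒ 8 + 9.** The C8–C9 bond is cut. A doubly activated methylene is best made by alkylating a copper acetylide with a primary allylic halide. The gain is two simple pieces. The demand is attack at C9 rather than at the fully substituted C1, under a base too weak to isomerise the skipped enyne.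

**8 ⇒ 7 ⇒ 4 + 5.** The C1–C2 bond is cut, and C9–Br goes back to C9–OH. An sp2–sp3 cross-coupling at an alkenyl iodide keeps the alkene geometry. The gain is a four-carbon and a five-carbon unit. The demand is tolerance of a free hydroxyl and suppression of β-hydride elimination.

**4 ⇒ 2 ⇒ 1.** The C1–I and C10–H bonds are cut back to an alkyne, and one O–Si bond is cut. Hydroxyl-directed trans-hydroalumination fixes the alkene geometry and, because only the free hydroxyl directs, tells the two ends of a symmetrical diol apart. The demand is a clean monoprotection.

## Other disconnections considered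

**Alternative 1:** The cut is C2–C3, made in the forward sense by a [3,3] shift that also breaks C5–C10 of a six-membered ring. The forward key step is KN(SiMe3)2/18-crown-6 alkoxide formation, anionic oxy-Cope ring expansion and trapping of the C10 enolate with PhNTf2 to give the ten-membered enol triflate A1.

- In its favour: the medium ring is formed by a charge-accelerated sigmatropic shift that needs no high dilution, and a chair transition state should set the E C4=C5 alkene. On ring formation this plan is the better of the two, since step 15 of the chosen route is an entropically and enthalpically costly closure.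
- Against it here: A1 contains none of the four stereocentres of 27. Its C6 and C8 carbinol centres are both destined to be destroyed. C1 carries a methyl group that still has to be oxidised to C1' after the triflate is reduced. C8 has to become a ketone and then a tetrasubstituted C8=C11 alkene with C12 cis to C7, and an olefination of a ketone flanked by two methylenes offers no geometric bias.
- Comparison: the chosen plan sets all stereocentres by reagent control on acyclic 20, whereas A1 leaves both epoxidations to the conformational bias of a flexible ring or to later directed chemistry. On step economy the early ring formation is offset by a long series of functional-group changes after A1.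

**Alternative 2:** The cut is C8–C9. The forward key step is an allyl–alkenyl Stille macrocyclisation (Pd2(dba)3, AsPh3, CuI) between a C9 allylic chloride and a C8 alkenylstannane, giving trienone A2.

- In its favour: A2 has the whole skeleton, the C6 ketone and all three alkenes in the geometries needed (C1' trans to C9, C12 cis to C7, E enone). Only desilylation, double epoxidation and acetylation remain. This endgame is shorter than the five steps after 22 in the chosen route and never passes through a β,γ-epoxy aldehyde; on both points it is the better plan. Both ring alkenes are still primary allylic alcohols, so titanium tartrate control remains available in principle, which makes it the equal of the chosen plan there.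
- Against it here: transmetalation of a fully substituted alkenylstannane is slow. The π-allyl intermediate can be attacked at C9 or at C1 and can lose its geometry by σ–π–σ interconversion. A2 is a β,γ-unsaturated ketone inside a skipped triene and may conjugate.
- Comparison: the decisive difference is that the epoxidations would act on alkenes held in a medium ring, where one face of each alkene points into the ring; the face the tartrate prefers may not be the accessible one. The chosen plan avoids that conflict by epoxidising before closure. Fragment work towards the seco-stannane needs the same stereodefined tri- and tetrasubstituted alkenes, so total step count would be similar.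

**Alternative 3:** The cut is a pair of cyclobutane bonds, C1–C4 and C5–C10. A thermal [2+2] cycloreversion forms C4=C5 and C1=C10 and unzips a six-membered ring into the ten-membered dienone A3.

- Correction of the name: in dienone numbering the silyloxymethyl group of A3 sits on C6 and the acrylate on C9 (C1 and C8 in the numbering of 27). By CIP rules the C1=C10 alkene is E, because CH2OSi outranks the ring methylene; it is "Z" only in the sense that the two ring bonds are cis.
- In its favour: no macrocyclisation is needed, both alkene geometries arise stereospecifically from the cycloreversion, the C1' oxygen is already present, and the C8 stereocentre comes from the chiral pool. On ring construction and on the brevity of the early stages it is the equal or the better of the chosen plan.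
- Against it here: the only stereocentre of A3 is an sp3 C8 bearing an acrylate, whereas 27 needs C8 as the spiro-oxirane carbon. Isomerising the exocyclic methylene into the C8=C11 alkene with C12 cis to C7 erases that stereocentre, so the absolute configuration of C1, C10, C8 and C11 would need a new source. A3 is also a 1,5-diene (C5=C4–C3–C2–C1=C10) and may undergo Cope rearrangement at thermolysis temperatures, and it has two competing Michael acceptors.
- Comparison: after A3 the route still needs ester reduction, alkene isomerisation, two face-selective epoxidations on the ring and two acetylations. The chosen plan is longer before the ring exists but has every stereocentre secured before closure.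

Key step: step 11

## Route

Step 1
Reactants: 1 2-butyne-1,4-diol
Product: 2 4-(tert-butyldimethylsilyloxy)but-2-yn-1-ol
Conditions: NaH (1.0 equiv), THF, 0 °C; TBSCl (1.0 equiv), 0 °C → rt
Reagents that add atoms: tert-butyldimethylsilyl chloride CC(C)(C)[Si](C)(C)Cl
Why: O-silylation of the sparingly soluble monosodium alkoxide of a symmetrical diol favours the monoether; this masks the future C1' oxygen and leaves the C9 hydroxyl free to direct step 2.

Step 2
Reactants: 2 4-(tert-butyldimethylsilyloxy)but-2-yn-1-ol
Product: 4 (Z)-4-(tert-butyldimethylsilyloxy)-3-iodobut-2-en-1-ol, via cyclic alkenylalanate 3 (not isolated)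
Conditions: NaAlH2(OCH2CH2OMe)2, THF, 0 °C; EtOAc; then I2, THF, −78 → 0 °C
Reagents that add atoms: iodine II
Why: Hydroxyl-directed trans-hydroalumination of a propargylic alcohol delivers hydride to the proximal alkyne carbon (C10) and aluminium to the distal one (C1) in a five-membered chelate; iodinolysis with retention gives the Z iodoalkene, which fixes C1' trans to C9.

Step 3
Reactants: 4 (Z)-4-(tert-butyldimethylsilyloxy)-3-iodobut-2-en-1-ol; 5 5-bromopent-2-yne
Product: 7 (E)-3-[(tert-butyldimethylsilyloxy)methyl]oct-2-en-6-yn-1-ol, via pent-3-ynylzinc bromide 6 (not isolated)
Conditions: 5, Zn dust, LiCl, THF, 50 °C; then 4, PdCl2(dppf) (5 mol %), THF, rt → 50 °C (2.5 equiv of 6)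
Reagents that add atoms: none
Why: Negishi sp3–sp2 cross-coupling: zinc insertion into the alkyl bromide, then oxidative addition of the alkenyl iodide to zerovalent palladium, transmetalation and reductive elimination with retention of alkene geometry; the bidentate phosphine suppresses β-hydride elimination and excess zinc reagent covers the free hydroxyl.

Step 4
Reactants: 7 (E)-3-[(tert-butyldimethylsilyloxy)methyl]oct-2-en-6-yn-1-ol
Product: 8 (E)-1-bromo-3-[(tert-butyldimethylsilyloxy)methyl]oct-2-en-6-yne
Conditions: CBr4, PPh3, CH2Cl2, 0 °C
Reagents that add atoms: carbon tetrabromide BrC(Br)(Br)Br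
Why: Appel bromination of a primary allylic alcohol by SN2 displacement of the oxyphosphonium; allylic transposition is disfavoured because C1 is fully substituted, and the silyl ether and alkyne are untouched.

Step 5
Reactants: 8 (E)-1-bromo-3-[(tert-butyldimethylsilyloxy)methyl]oct-2-en-6-yne; 9 propargyl alcohol
Product: 10 (E)-6-[(tert-butyldimethylsilyloxy)methyl]undec-5-ene-2,9-diyn-1-ol
Conditions: CuI (20 mol %), n-Bu4NI (20 mol %), K2CO3, DMF, rt
Reagents that add atoms: none
Why: Copper acetylide alkylation of a primary allylic bromide forms C8–C9; attack at C9 is preferred over the fully substituted C1, and the carbonate base is too weak to isomerise the skipped enyne or to O-alkylate the alcohol.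

Step 6
Reactants: 10 (E)-6-[(tert-butyldimethylsilyloxy)methyl]undec-5-ene-2,9-diyn-1-ol
Product: 12 (2Z,5E)-6-[(tert-butyldimethylsilyloxy)methyl]-3-iodo-2-methylundeca-2,5-dien-9-yn-1-ol, via cyclic alkenylmagnesium alkoxide 11 (not isolated)
Conditions: MeMgBr (4 equiv), CuI (20 mol %), THF, −20 °C → rt; then I2, THF, −78 → 0 °C
Reagents that add atoms: methylmagnesium bromide C[Mg]Br; iodine II
Why: Copper-catalysed anti-carbomagnesiation of a 2-alkyn-1-ol: the magnesium alkoxide directs methyl to C11 and magnesium to C8 in a five-membered chelate, so iodinolysis with retention gives the tetrasubstituted Z iodoalkene with iodine cis to C12; the C4≡C5 alkyne has no directing group and stays inert.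

Step 7
Reactants: 12 (2Z,5E)-6-[(tert-butyldimethylsilyloxy)methyl]-3-iodo-2-methylundeca-2,5-dien-9-yn-1-ol
Product: 13 tetrahydropyran-2-yl ether of 12 at the C12 oxygen (both acetal epimers)
Conditions: 3,4-dihydro-2H-pyran, PPTS (cat.), CH2Cl2, rt
Reagents that add atoms: 3,4-dihydro-2H-pyran C1CCOC=C1
Why: Acid-catalysed addition of the alcohol to the enol ether gives an acetal that is inert to organolithiums and cannot migrate to carbon, unlike a silyl ether placed cis to the C8–Li of step 8.

Step 8
Reactants: 13 tetrahydropyran-2-yl ether of 12; 14 ethylene oxide
Product: 17 (2Z,5E)-3-(2-hydroxyethyl)-6-(hydroxymethyl)-2-methylundeca-2,5-dien-9-yn-1-ol carrying tert-butyldiphenylsilyl on the C6 oxygen plus tetrahydropyran-2-yl on the C12 oxygen plus tert-butyldimethylsilyl on the C1' oxygen, via alkenyllithium 15 (not isolated), via lithium alkoxide 16 (not isolated)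
Conditions: t-BuLi (2.1 equiv), Et2O, −78 °C; 14 (5 equiv), −78 → 0 °C; then TBDPSCl, imidazole, THF/DMF, 0 °C → rt
Reagents that add atoms: tert-butyl(chloro)diphenylsilane CC(C)(C)[Si](Cl)(c1ccccc1)c1ccccc1
Why: Iodine–lithium exchange keeps the alkene geometry, and SN2 opening of ethylene oxide by the alkenyllithium adds C7–C6 cis to C12; the lithium alkoxide is silylated in the same flask (isolating the alcohol first is a trivial variant).

Step 9
Reactants: 17 alkyne tri-ether
Product: 19 (2Z,5E,9E)-3-(2-hydroxyethyl)-6-(hydroxymethyl)-10-iodo-2-methylundeca-2,5,9-trien-1-ol carrying the same three ether groups as 17, via alkenylzirconocene chloride 18 (not isolated)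
Conditions: Cp2Zr(H)Cl (2.5 equiv), THF, 50 °C; then I2, THF, 0 °C
Reagents that add atoms: iodine II
Why: Hydrozirconation adds Zr–H syn across the alkyne, and excess reagent with warming equilibrates the alkenylzirconium towards the less hindered methyl-bearing C5; iodinolysis with retention gives the E iodoalkene (C3 trans to I), while tri- and tetrasubstituted alkenes react far more slowly.

Step 10
Reactants: 19 iodoalkene tri-ether
Product: 20 (2Z,5E,9E)-3-[2-(tert-butyldiphenylsilyloxy)ethyl]-6-(hydroxymethyl)-10-iodo-2-methylundeca-2,5,9-trien-1-ol
Conditions: CSA (0.1 equiv), MeOH/CH2Cl2, 0 °C → rt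
Reagents that add atoms: none
Why: Acid-catalysed methanolysis cleaves the acetal and the primary tert-butyldimethylsilyl ether, while the bulkier tert-butyldiphenylsilyl ether is far more stable to acid and stays on C6; iodoalkene and skipped diene are inert to these conditions.

Step 11
Reactants: 20 acyclic dienediol
Product: 22 bis-epoxy diol, C1 R, C10 R, C11 R, C8 R (descriptor for the open chain), both hydroxyls free, C6 tert-butyldiphenylsilyl ether, E iodoalkene intact, via mono-epoxy diol 21 (not isolated)
Conditions: Ti(OiPr)4 (2.4 equiv), D-(−)-diethyl tartrate (2.9 equiv), tBuOOH (6 equiv, anhydrous), 4 Å MS, CH2Cl2, −20 °C, 24–48 h; Me2S, then sat. aq. Na2SO4 work-up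
Reagents that add atoms: tert-butyl hydroperoxide CC(C)(C)OO
Why: Each allylic hydroxyl exchanges with isopropoxide on the dimeric titanium tartrate, tBuOOH binds the same tetravalent titanium centre, and its distal oxygen is passed to the coordinated alkene in a concerted spiro-type transition state. The closest known reaction type is the Sharpless asymmetric epoxidation of trisubstituted and tetrasubstituted primary allylic alcohols, applied here twice on one substrate. Oxirane B (C1–C10) and oxirane C (C8–C11) each close by suprafacial transfer of one oxygen atom to one alkene face, both C–O bonds of a ring forming together, so no exo or endo cyclisation mode is involved. C1 and C11 are set by the tartrate: the L-(+)-ester gives the 2S series with geraniol-type alcohols, and because hydroxymethyl, distal alkene carbon and third substituent rank alike at C1 and C11, D-(−)-diethyl tartrate should give R at both. C10 and C8 follow stereospecifically from syn addition to the E C10=C1 alkene (C1' trans to C9) and the Z C8=C11 alkene (C12 cis to C7). The step needs chemoselectivity for the two allylic alcohols over the iodoalkene, which has no coordinating hydroxyl and is electron-poor, and complete conversion of the slower tetrasubstituted alkene, for which stoichiometric titanium tartrate and extended time are planned after the trisubstituted alkene has reacted via 21. Titanium-promoted opening of the first oxirane by the remaining hydroxyl is held back by low temperature, full tartrate loading and a non-acidic work-up. Two reagent-controlled events in one molecule turn most minor-face product into a separable diastereomer, which should raise the enantiomeric purity of 22.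

Step 12
Reactants: 22 bis-epoxy diol
Product: 23 bis-epoxy diacetate (C1' and C12 acetates, C6 tert-butyldiphenylsilyl ether)
Conditions: Ac2O, pyridine, DMAP (cat.), CH2Cl2, 0 °C
Reagents that add atoms: acetic anhydride CC(=O)OC(C)=O
Why: DMAP-catalysed acylation of two primary alcohols under non-acidic conditions; capping the hydroxyls removes the nucleophiles that could open the oxiranes (Payne-type or cross-ring attack).

Step 13
Reactants: 23 bis-epoxy diacetate
Product: 24 C6 primary alcohol (bis-epoxy diacetate, silyl group removed)
Conditions: TBAF/AcOH (1:1, 3 equiv), THF, 0 °C → rt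
Reagents that add atoms: none
Why: Fluoride-driven desilylation buffered with acetic acid; buffering avoids acetate cleavage by basic fluoride, and the absence of strong acid keeps the freed C6 hydroxyl from opening oxirane C.

Step 14
Reactants: 24 C6 primary alcohol
Product: 25 C6 aldehyde (β,γ-epoxy aldehyde, E iodoalkene at C5)
Conditions: Dess–Martin periodinane, pyridine, CH2Cl2, 0 °C; used at once
Reagents that add atoms: none
Why: Dess–Martin oxidation of a primary alcohol stops at the aldehyde under buffered, non-basic conditions; the product is not stored because enolisation towards C7 would open oxirane C.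

Step 15
Reactants: 25 C6 aldehyde
Product: 26 ten-membered allylic alcohol (C5–C6 bond closed, C6 carbinol as both epimers, E C4=C5 alkene)
Conditions: CrCl2 (10 equiv), NiCl2 (1 mol % of the chromium), degassed DMSO/THF, rt, slow addition to about 0.002 M
Reagents that add atoms: none
Why: Intramolecular Nozaki–Hiyama–Kishi reaction: nickel activates the alkenyl iodide, transmetalation gives a trivalent alkenylchromium species that adds chemoselectively to the aldehyde with retention of the E geometry; high dilution and the two oxiranes acting as turn elements favour closure, and the new C6 stereocentre is removed in step 16.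

Step 16
Reactants: 26 ten-membered allylic alcohol
Product: 27 CNP0185847.3 (target)
Conditions: Dess–Martin periodinane, pyridine, CH2Cl2, 0 °C → rt
Reagents that add atoms: none
Why: Dess–Martin oxidation of the secondary allylic alcohol gives the enone and erases the C6 stereocentre; the buffered neutral medium spares the β,γ-epoxy ketone, both oxiranes and both acetates.

## Compound list

1 | 2-butyne-1,4-diol | OCC#CCO | starting material
2 | 4-(tert-butyldimethylsilyloxy)but-2-yn-1-ol | OCC#CCO[Si](C)(C)C(C)(C)C | intermediate
3 | cyclic alkenylalanate, sodium salt (Al on C1 and on the C9 oxygen; not isolated) | [Na+].COCCO[Al-]1(OCCOC)OCC=C1CO[Si](C)(C)C(C)(C)C | intermediate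
4 | (Z)-4-(tert-butyldimethylsilyloxy)-3-iodobut-2-en-1-ol | OC/C=C(/CO[Si](C)(C)C(C)(C)C)I | intermediate
5 | 5-bromopent-2-yne | CC#CCCBr | starting material
6 | pent-3-ynylzinc bromide (not isolated) | CC#CCC[Zn]Br | intermediate
7 | (E)-3-[(tert-butyldimethylsilyloxy)methyl]oct-2-en-6-yn-1-ol | OC/C=C(/CO[Si](C)(C)C(C)(C)C)CCC#CC | intermediate
8 | (E)-1-bromo-3-[(tert-butyldimethylsilyloxy)methyl]oct-2-en-6-yne | BrC/C=C(/CO[Si](C)(C)C(C)(C)C)CCC#CC | intermediate
9 | propargyl alcohol | C#CCO | starting material
10 | (E)-6-[(tert-butyldimethylsilyloxy)methyl]undec-5-ene-2,9-diyn-1-ol | OCC#CC/C=C(/CO[Si](C)(C)C(C)(C)C)CCC#CC | intermediate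
11 | cyclic alkenylmagnesium alkoxide (Mg on C8 and on the C12 oxygen, methyl on C11; not isolated) | CC1=C(C/C=C(/CO[Si](C)(C)C(C)(C)C)CCC#CC)[Mg]OC1 | intermediate
12 | (2Z,5E)-6-[(tert-butyldimethylsilyloxy)methyl]-3-iodo-2-methylundeca-2,5-dien-9-yn-1-ol | C/C(CO)=C(/I)C/C=C(/CO[Si](C)(C)C(C)(C)C)CCC#CC | intermediate
13 | tetrahydropyran-2-yl ether of 12 (acetal carbon as both epimers) | C/C(COC1CCCCO1)=C(/I)C/C=C(/CO[Si](C)(C)C(C)(C)C)CCC#CC | intermediate
14 | ethylene oxide | C1CO1 | starting material
15 | alkenyllithium from 13 (Li on C8, geometry retained; not isolated) | C/C(COC1CCCCO1)=C(/[Li])C/C=C(/CO[Si](C)(C)C(C)(C)C)CCC#CC | intermediate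
16 | lithium alkoxide at C6 (C7–C6 arm cis to C12; not isolated) | [Li]OCC/C(=C(/C)COC1CCCCO1)C/C=C(/CO[Si](C)(C)C(C)(C)C)CCC#CC | intermediate
17 | alkyne tri-ether: C6 tert-butyldiphenylsilyl ether, C12 tetrahydropyran-2-yl ether, C1' tert-butyldimethylsilyl ether of (2Z,5E)-3-(2-hydroxyethyl)-6-(hydroxymethyl)-2-methylundeca-2,5-dien-9-yn-1-ol | CC(C)(C)[Si](c1ccccc1)(c1ccccc1)OCC/C(=C(/C)COC1CCCCO1)C/C=C(/CO[Si](C)(C)C(C)(C)C)CCC#CC | intermediate
18 | alkenylzirconocene chloride (Zr on C5, H on C4, syn; not isolated) | CC(C)(C)[Si](c1ccccc1)(c1ccccc1)OCC/C(=C(/C)COC1CCCCO1)C/C=C(/CO[Si](C)(C)C(C)(C)C)CC/C=C(\C)[Zr](Cl)(C1C=CC=C1)C1C=CC=C1 | intermediate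
19 | iodoalkene tri-ether: same three ethers on (2Z,5E,9E)-3-(2-hydroxyethyl)-6-(hydroxymethyl)-10-iodo-2-methylundeca-2,5,9-trien-1-ol | CC(C)(C)[Si](c1ccccc1)(c1ccccc1)OCC/C(=C(/C)COC1CCCCO1)C/C=C(/CO[Si](C)(C)C(C)(C)C)CC/C=C(\C)I | intermediate
20 | (2Z,5E,9E)-3-[2-(tert-butyldiphenylsilyloxy)ethyl]-6-(hydroxymethyl)-10-iodo-2-methylundeca-2,5,9-trien-1-ol (precursor of the key step) | CC(C)(C)[Si](c1ccccc1)(c1ccccc1)OCC/C(=C(/C)CO)C/C=C(/CO)CC/C=C(\C)I | intermediate
21 | mono-epoxy diol: oxirane B only (C1 R, C10 R), E C8=C11 alkene intact (not isolated) | CC(C)(C)[Si](c1ccccc1)(c1ccccc1)OCC/C(=C(/C)CO)C[C@H]1O[C@@]1(CO)CC/C=C(\C)I | intermediate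
22 | bis-epoxy diol: C1 R, C10 R, C11 R, C8 R; C6 tert-butyldiphenylsilyl ether; E iodoalkene (product of the key step) | CC(C)(C)[Si](c1ccccc1)(c1ccccc1)OCC[C@]3(C[C@H]1O[C@@]1(CO)CC/C=C(\C)I)O[C@]3(C)CO | intermediate
23 | bis-epoxy diacetate of 22 | CC(C)(C)[Si](c1ccccc1)(c1ccccc1)OCC[C@]3(C[C@H]1O[C@@]1(COC(C)=O)CC/C=C(\C)I)O[C@]3(C)COC(C)=O | intermediate
24 | C6 primary alcohol (desilylated 23) | OCC[C@]3(C[C@H]1O[C@@]1(COC(C)=O)CC/C=C(\C)I)O[C@]3(C)COC(C)=O | intermediate
25 | C6 aldehyde | O=CC[C@]3(C[C@H]1O[C@@]1(COC(C)=O)CC/C=C(\C)I)O[C@]3(C)COC(C)=O | intermediate
26 | ten-membered allylic alcohol, C6 carbinol as both epimers, other centres as in 27 | CC(=O)OC[C@]12CC/C=C(\C)C(O)C[C@]3(C[C@H]1O2)O[C@]3(C)COC(C)=O | intermediate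
27 | CNP0185847.3 | CC(=O)OC[C@]12CC/C=C(\C)C(=O)C[C@]3(C[C@H]1O2)O[C@]3(C)COC(C)=O | target

## Step count and least certain steps

Total: 16 steps. Longest linear sequence: 16 steps, from 1 to 27; compounds 5, 9 and 14 each enter in a single step.

**Step 11 (key step).** The likely failures are incomplete oxygen transfer to the hindered tetrasubstituted Z allylic alcohol, loss of facial selectivity there, and titanium-promoted intramolecular opening of the first oxirane by the hydroxyl that is still free. All three grow with the long exposure to stoichiometric Lewis acid that the slow alkene requires. The fallback separates the two events. It sets out from 20 and runs a catalytic titanium tartrate epoxidation (Ti(OiPr)4, D-(−)-diisopropyl tartrate, about one equivalent of tBuOOH, −20 °C) that stops at the faster trisubstituted alkene, so that the mono-epoxy diol 21 is isolated. The tetrasubstituted alcohol is then epoxidised with a vanadium–bishydroxamic acid catalyst (VO(OiPr)3, C2-symmetric chiral bishydroxamic acid, tBuOOH, toluene, 0 °C). This system is far less Lewis acidic, and the ligand enantiomer is chosen to address the same face. The fallback returns to the route at 22.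

**Step 6.** Methyl is a reluctant group in copper-catalysed carbomagnesiation of an internal alkynol. The prolonged exposure to excess Grignard reagent this may need can isomerise the doubly activated C9 methylene of the skipped enyne. The fallback sets out from 10 and replaces carbometalation by alkoxide-anchored trans-diboration (n-BuLi, then B2pin2, THF, 70 °C). This gives the 4-(pinacolboryl)-2,5-dihydro-1,2-oxaborol-2-ol F1, whose ring boron sits on C8 cis to C12 and whose pinacol boronate sits on C11. Suzuki–Miyaura methylation of the C11 boronate (MeI, Pd(PPh3)4, K3PO4) should give the 4-methyl oxaborol-2-ol F2. Iododeboronation of the ring boron with retention (N-iodosuccinimide, MeCN) then returns to the route at 12.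

**Step 8.** The hindered alkenyllithium may be quenched by proton transfer before it opens ethylene oxide, and lithium iodide competes for the epoxide; the result would be protodeiodinated material. The fallback sets out from 13 and forms the C7–C8 bond by palladium catalysis. Stille coupling with tributyl(vinyl)stannane (Pd2(dba)3, AsPh3, CuI, NMP) gives the 1,3-diene F3. Hydroboration of its monosubstituted vinyl group with 9-BBN and oxidation with NaBO3 gives the homoallylic alcohol F4; the internal alkyne and the more substituted alkenes react much more slowly. Silylation (TBDPSCl, imidazole) returns to the route at 17.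

**Step 15.** Closure of a strained ten-membered ring can lose to intermolecular coupling or to protodeiodination of the alkenylchromium species. The Lewis acidic trivalent chromium chloride that accumulates may also open the tetrasubstituted oxirane or promote β-elimination of the epoxy aldehyde. The fallback changes both the nucleophile and the metal; it sets out from 17, before the iodoalkene is made, and so also removes step 9 and its dependence on regiocontrol of the hydrozirconation.

- Acid methanolysis as in step 10 gives the alkyne diol F5.
- Double epoxidation as in step 11 gives the alkyne bis-epoxy diol F6.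
- Acetylation gives the diacetate F7.
- Buffered fluoride gives the alcohol F8.
- Dess–Martin oxidation gives the ynal F9.
- Nickel-catalysed alkyne–aldehyde reductive macrocyclisation (Ni(cod)2, free IMes carbene, Et3SiH, THF, high dilution) should add hydrogen and C6 syn across the alkyne. A small carbene ligand and the ten- over nine-membered closure favour bond formation at the methyl-bearing C5, which would give the E triethylsilyl ether F10.
- TBAF/AcOH removes the silyl group and returns to the route at 26.

## Further compounds

F0 | step 11 | none | none
F1 | step 6 | 3-substituted 4-(pinacolboryl)-2,5-dihydro-1,2-oxaborol-2-ol (ring boron on C8, boronate on C11) | OB1OCC(B2OC(C)(C)C(C)(C)O2)=C1C/C=C(/CO[Si](C)(C)C(C)(C)C)CCC#CC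
F2 | step 6 | 3-substituted 4-methyl-2,5-dihydro-1,2-oxaborol-2-ol | OB1OCC(C)=C1C/C=C(/CO[Si](C)(C)C(C)(C)C)CCC#CC
F3 | step 8 | 1,3-diene: vinyl group on C8 cis to C12, C12 tetrahydropyran-2-yl ether, C1' tert-butyldimethylsilyl ether | C=C/C(=C(/C)COC1CCCCO1)C/C=C(/CO[Si](C)(C)C(C)(C)C)CCC#CC
F4 | step 8 | C6 homoallylic alcohol (desilyl analogue of 17) | OCC/C(=C(/C)COC1CCCCO1)C/C=C(/CO[Si](C)(C)C(C)(C)C)CCC#CC
F5 | step 15 | (2Z,5E)-3-[2-(tert-butyldiphenylsilyloxy)ethyl]-6-(hydroxymethyl)-2-methylundeca-2,5-dien-9-yn-1-ol | CC(C)(C)[Si](c1ccccc1)(c1ccccc1)OCC/C(=C(/C)CO)C/C=C(/CO)CCC#CC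
F6 | step 15 | alkyne bis-epoxy diol (configuration as in 22) | CC(C)(C)[Si](c1ccccc1)(c1ccccc1)OCC[C@]3(C[C@H]1O[C@@]1(CO)CCC#CC)O[C@]3(C)CO
F7 | step 15 | alkyne bis-epoxy diacetate | CC(C)(C)[Si](c1ccccc1)(c1ccccc1)OCC[C@]3(C[C@H]1O[C@@]1(COC(C)=O)CCC#CC)O[C@]3(C)COC(C)=O
F8 | step 15 | alkyne bis-epoxy diacetate C6 alcohol | OCC[C@]3(C[C@H]1O[C@@]1(COC(C)=O)CCC#CC)O[C@]3(C)COC(C)=O
F9 | step 15 | alkyne bis-epoxy diacetate C6 aldehyde (ynal) | O=CC[C@]3(C[C@H]1O[C@@]1(COC(C)=O)CCC#CC)O[C@]3(C)COC(C)=O
F10 | step 15 | triethylsilyl ether of 26 | CC(=O)OC[C@]12CC/C=C(\C)C(O[Si](CC)(CC)CC)C[C@]3(C[C@H]1O2)O[C@]3(C)COC(C)=O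
A1 | alternative 1 | ten-membered E-cycloalkene with C10 enol triflate, C1 methyl, C6 PMB ether and C8 TBS ether | C\C1=C(OS(=O)(=O)C(F)(F)F)/C[C@H](O[Si](C)(C)C(C)(C)C)C[C@@H](OCc2ccc(OC)cc2)/C(C)=C/CC1
A2 | alternative 2 | ten-membered trienone bis-TBS ether | CC(C)(C)[Si](C)(C)OC/C1=C/C/C(=C(\C)CO[Si](C)(C)C(C)(C)C)CC(=O)/C(C)=C/CC1
A3 | alternative 3 | methyl 2-[(3E,7E)-4-methyl-8-(tert-butyldimethylsilyloxymethyl)-5-oxocyclodeca-3,7-dien-1-yl]acrylate, i.e. the 2-methyl-6-(silyloxymethyl)cyclodeca-2,6-dienone with the acrylate on C9 | O=C1C[C@H](C(=C)C(=O)OC)C/C=C(/CO[Si](C)(C)C(C)(C)C)CC/C=C1\C
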